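**Before you repeat.** If you repeat this run, you are watching a single product, Qe, in four flasks that differ in temperature.

| flask | Ji | Rx | Lx | Aj | temperature | time |
|---|---|---|---|---|---|---|
| north-west | 0.20 M | 0.240 M | 0.0400 M | 0.20 mM | 80 °C | 40 min |
| east | 0.20 M | 0.240 M | 0.0400 M | 0.20 mM | 100 °C | 40 min |
| north-east | 0.20 M | 0.240 M | 0.0400 M | 0.20 mM | 60 °C | 40 min |
| south | 0.20 M | 0.240 M | 0.0400 M | 0.20 mM | 40 °C | 40 min |

- the flask with the highest amount of Qe, in percent of the Ji charged ("all alike" if they lie within 1.5 percentage points) (north-west / east / north-east / south / all alike)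
- final Qe, as a percentage of the Ji charged, in north-west
- final Qe, as a percentage of the Ji charged, in east
- final Qe, as a percentage of the Ji charged, in north-east
- final Qe, as a percentage of the Ji charged, in south

- percentages count the Ji that a species holds: one Ji.Qe counts as two
- the list of constants is for 60 °C, to be carried to other temperatures by the activation energies and enthalpies

    Ji + Rx + Aj → Aj + Qe (k1 = 18 L² mol⁻² s⁻¹, Ea1 = 50.0 kJ mol⁻¹)
    Lx + Rx + Aj → Aj + Dx (k2 = 33 L² mol⁻² s⁻¹, Ea2 = 45.0 kJ mol⁻¹)
    Ji + Rx → Ji.Rx (k3 = 9.6 × 10⁻⁵ L mol⁻¹ s⁻¹, Ea3 = 62.0 kJ mol⁻¹)
    Ji + Qe → Ji.Qe (k4 = 0.0046 L mol⁻¹ s⁻¹, Ea4 = 66.0 kJ mol⁻¹)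
    Qe ⇌ Qa (K5 = 2.0, k5 = 0.0024 s⁻¹, Ea5 = 104 kJ mol⁻¹, ΔH5 = −13.0 kJ mol⁻¹)
    (constants at 60 °C)

**Main step.** Ji and Rx meet on Aj to give Qe. With nothing else running, a run in south turns 40.9% of the Ji into Qe, and a run in east turns 98.4%. By this count, heat wins.

**Adding Lx.** Lx competes for Rx: at the start of south, Rx goes 2.4 times faster to Qe than to Dx. The charge of Rx matches Ji plus Lx, so it can just serve both.

**Adding capture.** Now Ji also captures Qe as Ji.Qe. Making and capture both carry Ji as a factor, so Ji cancels when you compare them. Qe stops gaining at the crossing where Qe equals h times Rx, both counted as fractions of the Ji charged. Here h, the crossing ratio, is the making constant times Aj over the capture constant, a selectivity factor. It is 0.783 at the reference temperature. Capture has the steeper activation energy, by 16.0 kJ mol⁻¹, so h falls from 1.13 in south to 0.421 in east.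

**Adding Qa.** Qe and Qa share what survives capture. In east their relaxation half-life is 2.82 s, and the ratio K of Qa to Qe at equilibrium is 1.21. In a flask that finishes its Ji and Lx, each capture spares one Rx, so the share of Ji captured, c, equals the Rx left. The Qe and Qa together then hold one minus two c. Setting Qe at the crossing gives Qe as h over two plus h times one plus K. That is 14.4% for east, 16.5% for north-west and, reckoned as if finished, 18.0% for north-east.

South is different. Its half-life for settling, 38.6 min, is about as long as the run, so Qe there is under kinetic rather than thermodynamic control. Qe made at mid-run has had time for part of the change to Qa, which leaves about 31.9% before capture trims it. I therefore commit to south.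

**The check.** The forecast also names south, with 17% in north-west, 16.4% in east, 16.3% in north-east and 23.4% in south, because at the low temperature “Qe stays kinetically high”; its east stands above my 14.4%. The simulation gives south, with 17.1%, 16.3%, 16.1% and 23.8% in that order.

**Crossing read.** At the end of east, Rx stands at 26% of its own charge, which puts the crossing at 12.9% against 16.3% of Qe. In north-west the crossing stands at 16.4% against 17.1% of Qe. South ends far below its crossing of 78.2%, with 23.8%. Temperature's hold on capture is its largest single effect here: east minus south is −7.6 percentage points, and without that effect it becomes 15 points.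

The constants used here were set for the occasion.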